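1. A small charge is the place to start: the flask holds 1.05 M of second end groups against 1.0 M of first end groups. Follow one first end group and suppose that it takes one second end group to become a link. This flask's charges then give 105% as the ceiling, meaning the second end groups charged over the first end groups charged, the limit that second end groups set on the passage of first end groups through links; in this flask they are charged in more than the amount of first end groups.

| flask | first end groups | second end groups | scavenger | remark | time |
|---|---|---|---|---|---|
| summer | 1 M | 1.05 M | 0.60 M | run made earlier |  |
| noon | 1 M | 1.05 M | 2.4 M | run made earlier |  |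
| dawn | 1.5 M | 1.05 M | 1.2 M | run made earlier |  |
| flask | 1.0 M | 1.05 M | 1.20 M |  | 12 min |

| run | time / min | first end groups / % | links / % |
|---|---|---|---|
| summer | 1.00 | 38.6 | 44.9 |
| summer | 1.50 | 33.8 | 38.5 |
| summer | 2.50 | 26.3 | 30.3 |
| summer | 4.00 | 23.7 | 23.4 |
| summer | 8.00 | 12.6 | 7.6 |
| summer | 12.0 | 8.8 | 4.1 |
| noon | 1.00 | 36.8 | 44.3 |
| noon | 1.50 | 30.0 | 41.9 |
| noon | 2.50 | 22.8 | 35.1 |
| noon | 4.00 | 14.8 | 26.5 |
| noon | 8.00 | 4.9 | 11.5 |
| noon | 12.0 | 1.9 | 4.1 |
| dawn | 1.00 | 52.0 | 32.1 |
| dawn | 2.00 | 42.8 | 28.6 |
| dawn | 3.00 | 39.1 | 22.4 |
| dawn | 6.00 | 27.5 | 11.7 |
| dawn | 12.0 | 19.6 | 2.6 |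

(scatter of a reading: 1 percentage point)

- part of the first end groups that has reacted at 12 min
- share of the unused second end groups that is free and not bound as idle adduct, at 12 min

2. The flask's scavenger is twice that of the summer run and half that of the noon run, with the other charges alike. At 12 min, summer left 8.8% of the first end groups and noon left 1.9%.

3. Taking the midpoint on a ratio scale, my own reckoning leaves 4.09% in the flask, so 95.9% has reacted. That is less than the ceiling, by 9.1 percentage points.

4. The weak link is the ceiling itself. The dawn run's ceiling is 70.0%, yet dawn used more than that, 80.4%. The reforged reading is that the ceiling bounds the passage through links, while a first end group has a second fork, a side route.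

5. The forecast differs on this point, holding that “second end groups must be recycled”. It gives 95.2% (93.3% to 96.8%) of the first end groups reacted and 25% (12% to 45%) of the unused second end groups free. The earlier runs do not show the bound part, so the free share remains a guess.

The flask gives 95.5% of the first end groups reacted and 22.3% of the unused second end groups free.

    first end groups + second end groups → links + released group (k = 6.20 L mol⁻¹ min⁻¹)
    second end groups + released group ⇌ idle adduct, settled at all times (K = 87.0 L mol⁻¹)
    scavenger + released group → scavenged by-product (k = 1.20 L mol⁻¹ min⁻¹)
    links → over-reaction product (k = 0.380 min⁻¹)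
    2 first end groups → self-condensation product (k = 0.0290 L mol⁻¹ min⁻¹)

At 12.0 min, links and over-reaction product together hold 92.1% in the flask, under its ceiling of 105%, and self-condensation product holds 3.38%. The neighbour flask with 0.26 M of second end groups has a ceiling of 26.0%. There, at 12.0 min, second end groups stand at 0%, 51.9% of the first end groups have reacted, links and over-reaction product together hold 26.0%, and self-condensation product holds 25.9%.

Readings and results were computed on assumed constants, noise included.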